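**Plan**

- Enabling feature: ring A carries oxygen on C5, C7 and C8a and the acyl carbon C4 on C4a. It is an acylphloroglucinol, the shape a poly-β-carbonyl chain takes when its C6 closes onto its C1.
- Retrosynthesis: remove the benzyl group from the 3'-oxygen; cut O1–C2 (pyranone, cyclodehydration) to diketone 17; cut C4a–C5 (ring A, Claisen) to the open tetraketo ester 15.
- Ester 15 is cut at chain bonds C8–C9, C6–C7 and C4–C5 and at the ester mask, giving B-ring acid 8, two acetyl donors and dioxinone 9.
- Forward, B ring: acid 8 comes from 2-hydroxy-3,4-dimethoxybenzaldehyde by a formyl transposition (Baeyer–Villiger oxidation, then ortho-formylation), which fixes the 3-benzyloxy-2,4,5-trimethoxy pattern without regiochemical ambiguity.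
- Forward, chain and rings: three terminal Claisen acylations on the dioxinone (acetyl, acetyl, aroyl), methanolysis to 15, Claisen fold to ring A, acid closure of ring C, hydrogenolysis.
- Stereochemistry: the target has no stereocentre and no stereogenic double bond, so nothing has to be controlled.

Key step: step 10

Remark: the poly-β-carbonyl compounds 11, 13 and 15 are drawn as keto forms although they should exist largely as enols. They are meant to be carried forward crude, and the excess of 11 from step 8 is to be removed at the stage of the stable aromatic compound 17.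

**Route**

Step 1
Reactants: 1 2-hydroxy-3,4-dimethoxybenzaldehyde
Product: 2 2-(benzyloxy)-3,4-dimethoxybenzaldehyde
Conditions: BnBr, K2CO3, DMF, 60 °C
Reagents that add atoms: benzyl bromide, BrCc1ccccc1
Why: Williamson etherification of the only phenol, which carbonate in DMF deprotonates despite its hydrogen bond to the aldehyde.

Step 2
Reactants: 2 2-(benzyloxy)-3,4-dimethoxybenzaldehyde
Product: 4 2-(benzyloxy)-3,4-dimethoxyphenol, via 2-(benzyloxy)-3,4-dimethoxyphenyl formate 3 (not isolated)
Conditions: mCPBA, CH2Cl2, 0 °C → rt; then K2CO3 (cat.), MeOH, rt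
Reagents that add atoms: 3-chloroperoxybenzoic acid, OOC(=O)c1cccc(Cl)c1
Why: Baeyer–Villiger (Dakin-type) oxidation, in which the aryl group activated by ortho-benzyloxy and para-methoxy migrates in preference to hydride to give formate 3, which mild methanolysis should cleave to the phenol.

Step 3
Reactants: 4 2-(benzyloxy)-3,4-dimethoxyphenol
Product: 6 3-(benzyloxy)-2-hydroxy-4,5-dimethoxybenzaldehyde, via 2-(benzyloxy)-6-(hydroxymethyl)-3,4-dimethoxyphenol 5 (not isolated)
Conditions: (CH2O)n, MgCl2, Et3N, MeCN, reflux; then 1 M HCl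
Reagents that add atoms: formaldehyde (as paraformaldehyde), C=O
Why: Magnesium-mediated ortho-formylation (Casnati–Skattebøl), in which the magnesium phenoxide delivers formaldehyde to the only free ortho carbon and a second formaldehyde oxidises alcohol 5 by hydride transfer, the para position being blocked by methoxy.

Step 4
Reactants: 6 3-(benzyloxy)-2-hydroxy-4,5-dimethoxybenzaldehyde
Product: 7 3-(benzyloxy)-2,4,5-trimethoxybenzaldehyde
Conditions: MeI, K2CO3, DMF, 40 °C
Reagents that add atoms: iodomethane, CI
Why: Williamson methylation of the single remaining phenol, which completes the 2,4,5-trimethoxy pattern around the benzyl-protected 3-oxygen.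

Step 5
Reactants: 7 3-(benzyloxy)-2,4,5-trimethoxybenzaldehyde
Product: 8 3-(benzyloxy)-2,4,5-trimethoxybenzoic acid
Conditions: NaClO2, NaH2PO4, 2-methyl-2-butene, t-BuOH/H2O, rt
Reagents that add atoms: sodium chlorite, [Na+].[O-]Cl=O
Why: Pinnick oxidation of the aldehyde, with the alkene scavenger intercepting hypochlorous acid so that the electron-rich ring should not be chlorinated.

Step 6
Reactants: 9 2,2,6-trimethyl-4H-1,3-dioxin-4-one
Product: 10 2,2-dimethyl-6-(2-oxopropyl)-4H-1,3-dioxin-4-one
Conditions: 9 (2 equiv), LiHMDS (2 equiv), THF, −78 °C; AcCl (1 equiv), −78 → −20 °C; 1 M HCl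
Reagents that add atoms: acetyl chloride, CC(=O)Cl
Why: Vinylogous Claisen acylation of the lithium dienolate at its γ-carbon, the second equivalent of dienolate deprotonating the more acidic product and so preventing double acylation.

Step 7
Reactants: 10 2,2-dimethyl-6-(2-oxopropyl)-4H-1,3-dioxin-4-one
Product: 11 6-(2,4-dioxopentyl)-2,2-dimethyl-4H-1,3-dioxin-4-one
Conditions: LDA (2.2 equiv), THF, −78 → −40 °C; MeC(O)N(OMe)Me, −78 °C; cold 1 M HCl
Reagents that add atoms: N-methoxy-N-methylacetamide, CC(=O)N(C)OC
Why: Polyanion Claisen acylation, in which the dianion reacts at its last-formed terminal carbanion and the chelated tetrahedral adduct of the Weinreb amide blocks over-addition and proton transfer.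

Step 8
Reactants: 8 3-(benzyloxy)-2,4,5-trimethoxybenzoic acid; 11 6-(2,4-dioxopentyl)-2,2-dimethyl-4H-1,3-dioxin-4-one
Product: 13 6-{6-[3-(benzyloxy)-2,4,5-trimethoxyphenyl]-2,4,6-trioxohexyl}-2,2-dimethyl-4H-1,3-dioxin-4-one, via 3-(benzyloxy)-2,4,5-trimethoxybenzoyl chloride 12 (not isolated)
Conditions: 8, (COCl)2, DMF (cat.), CH2Cl2, rt, then evaporation; 11 (2 equiv), LDA (6.2 equiv), THF, −78 → −20 °C; 12, −78 °C; cold 1 M HCl
Reagents that add atoms: none
Why: Polyanion Claisen aroylation, in which the trianion of 11 attacks the non-enolisable acid chloride through its terminal carbanion, the second equivalent of trianion taking up the proton of the more acidic product and the lithium enolates masking every ketone until the cold acidic quench.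

Step 9
Reactants: 13 6-{6-[3-(benzyloxy)-2,4,5-trimethoxyphenyl]-2,4,6-trioxohexyl}-2,2-dimethyl-4H-1,3-dioxin-4-one
Product: 15 methyl 9-[3-(benzyloxy)-2,4,5-trimethoxyphenyl]-3,5,7,9-tetraoxononanoate, via acylketene 14 (not isolated)
Conditions: MeOH (20 equiv), PhMe, 110 °C (sealed tube), short heating
Reagents that add atoms: methanol, CO
Why: Thermal retro-hetero-Diels–Alder loss of acetone from the dioxinone gives acylketene 14, which the large excess of methanol should capture as the methyl ester under neutral conditions.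

Step 10
Reactants: 15 methyl 9-[3-(benzyloxy)-2,4,5-trimethoxyphenyl]-3,5,7,9-tetraoxononanoate
Product: 17 1-[3-(benzyloxy)-2,4,5-trimethoxyphenyl]-3-(2,4,6-trihydroxyphenyl)propane-1,3-dione, via cyclohexane-1,3,5-trione tautomer 16 (not isolated)
Conditions: Mg(OMe)2 (8 equiv), MeOH, rt → 50 °C; then cold 1 M HCl
Reagents that add atoms: none
Why: Magnesium methoxide should convert 15 into chelated magnesium enolates of the C7/C9 and C3/C5 β-dicarbonyl units; chain C6, nucleophilic through the C5 enolate, then adds to the ester carbonyl C1, methoxide leaves, and triketone 16 enolises to the aromatic phloroglucinol. The closest known reaction type is the magnesium-alkoxide-mediated Claisen cyclisation of 3,5,7-triketo esters, and of the pyrones that mask them, to acylphloroglucinols, the laboratory counterpart of the chalcone-synthase fold. The carbocycle closes in a 6-(enolendo)-exo-trig mode and forms the C6–C1 bond, which is C4a–C5 of the flavone. No stereocentre is created. The step needs Claisen closure to beat the aldol closures C2→C7, C4→C9 and C8→C3. Anhydrous magnesium chelation should secure this, because the most acidic, aroyl-flanked C8 stays enolised and so masks C7 and C9 as electrophiles, the ester C1 is the carbonyl least tied up as an enolate, and aldol adducts can revert whereas the Claisen product is drained as its stable magnesium phenoxide.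

Step 11
Reactants: 17 1-[3-(benzyloxy)-2,4,5-trimethoxyphenyl]-3-(2,4,6-trihydroxyphenyl)propane-1,3-dione
Product: 19 2-[3-(benzyloxy)-2,4,5-trimethoxyphenyl]-5,7-dihydroxy-4H-chromen-4-one, via 2-hydroxyflavanone hemiketal 18 (not isolated)
Conditions: H2SO4 (cat.), AcOH, 60 °C
Reagents that add atoms: none
Why: Acid-catalysed cyclodehydration as in the Baker–Venkataraman flavone endgame, an ortho phenol adding to the aryl ketone to give hemiketal 18, which loses water to the pyranone (O1–C2 bond) under conditions mild enough to keep the benzyl ether.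

Step 12
Reactants: 19 2-[3-(benzyloxy)-2,4,5-trimethoxyphenyl]-5,7-dihydroxy-4H-chromen-4-one
Product: 20 5,7-dihydroxy-2-(3-hydroxy-2,4,5-trimethoxyphenyl)-4H-chromen-4-one (5,7,3'-trihydroxy-2',4',5'-trimethoxyflavone)
Conditions: H2 (1 atm), 10% Pd/C, EtOAc/MeOH, rt
Reagents that add atoms: none
Why: Hydrogenolysis of the benzyl aryl ether over palladium, under which the methyl ethers and the pyranone double bond of the flavone should stay untouched at ambient pressure and temperature.

**Compound list**

1 | 2-hydroxy-3,4-dimethoxybenzaldehyde | COc1ccc(C=O)c(O)c1OC | starting material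
2 | 2-(benzyloxy)-3,4-dimethoxybenzaldehyde | COc1ccc(C=O)c(OCc2ccccc2)c1OC | intermediate
3 | 2-(benzyloxy)-3,4-dimethoxyphenyl formate | COc1ccc(OC=O)c(OCc2ccccc2)c1OC | intermediate (not isolated)
4 | 2-(benzyloxy)-3,4-dimethoxyphenol | COc1ccc(O)c(OCc2ccccc2)c1OC | intermediate
5 | 2-(benzyloxy)-6-(hydroxymethyl)-3,4-dimethoxyphenol | COc1cc(CO)c(O)c(OCc2ccccc2)c1OC | intermediate (not isolated)
6 | 3-(benzyloxy)-2-hydroxy-4,5-dimethoxybenzaldehyde | COc1cc(C=O)c(O)c(OCc2ccccc2)c1OC | intermediate
7 | 3-(benzyloxy)-2,4,5-trimethoxybenzaldehyde | COc1cc(C=O)c(OC)c(OCc2ccccc2)c1OC | intermediate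
8 | 3-(benzyloxy)-2,4,5-trimethoxybenzoic acid | COc1cc(C(=O)O)c(OC)c(OCc2ccccc2)c1OC | intermediate
9 | 2,2,6-trimethyl-4H-1,3-dioxin-4-one | CC1=CC(=O)OC(C)(C)O1 | starting material
10 | 2,2-dimethyl-6-(2-oxopropyl)-4H-1,3-dioxin-4-one | CC(=O)CC1=CC(=O)OC(C)(C)O1 | intermediate
11 | 6-(2,4-dioxopentyl)-2,2-dimethyl-4H-1,3-dioxin-4-one | CC(=O)CC(=O)CC1=CC(=O)OC(C)(C)O1 | intermediate
12 | 3-(benzyloxy)-2,4,5-trimethoxybenzoyl chloride | COc1cc(C(Cl)=O)c(OC)c(OCc2ccccc2)c1OC | intermediate (not isolated)
13 | 6-{6-[3-(benzyloxy)-2,4,5-trimethoxyphenyl]-2,4,6-trioxohexyl}-2,2-dimethyl-4H-1,3-dioxin-4-one | COc1cc(C(=O)CC(=O)CC(=O)CC2=CC(=O)OC(C)(C)O2)c(OC)c(OCc3ccccc3)c1OC | intermediate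
14 | 9-[3-(benzyloxy)-2,4,5-trimethoxyphenyl]non-1-ene-1,3,5,7,9-pentone (acylketene) | COc1cc(C(=O)CC(=O)CC(=O)CC(=O)C=C=O)c(OC)c(OCc2ccccc2)c1OC | intermediate (not isolated)
15 | methyl 9-[3-(benzyloxy)-2,4,5-trimethoxyphenyl]-3,5,7,9-tetraoxononanoate | COC(=O)CC(=O)CC(=O)CC(=O)CC(=O)c1cc(OC)c(OC)c(OCc2ccccc2)c1OC | intermediate
16 | 2-{3-[3-(benzyloxy)-2,4,5-trimethoxyphenyl]-3-oxopropanoyl}cyclohexane-1,3,5-trione | O=C1CC(=O)C(C(=O)CC(=O)c2cc(OC)c(OC)c(OCc3ccccc3)c2OC)C(=O)C1 | intermediate (not isolated)
17 | 1-[3-(benzyloxy)-2,4,5-trimethoxyphenyl]-3-(2,4,6-trihydroxyphenyl)propane-1,3-dione | O=C(CC(=O)c1c(O)cc(O)cc1O)c1cc(OC)c(OC)c(OCc2ccccc2)c1OC | intermediate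
18 | 2-[3-(benzyloxy)-2,4,5-trimethoxyphenyl]-2,5,7-trihydroxy-2,3-dihydro-4H-chromen-4-one (racemic hemiketal) | COc1cc(C2(O)CC(=O)c3c(O)cc(O)cc3O2)c(OC)c(OCc4ccccc4)c1OC | intermediate (not isolated)
19 | 2-[3-(benzyloxy)-2,4,5-trimethoxyphenyl]-5,7-dihydroxy-4H-chromen-4-one | COc1cc(-c2cc(=O)c3c(O)cc(O)cc3o2)c(OC)c(OCc4ccccc4)c1OC | intermediate
20 | 5,7-dihydroxy-2-(3-hydroxy-2,4,5-trimethoxyphenyl)-4H-chromen-4-one | COc1cc(-c2cc(=O)c3c(O)cc(O)cc3o2)c(OC)c(O)c1OC | target

**Step count and risks**

Total step count: 12. Longest linear sequence: 10 steps (steps 1–5 and 8–12, from 1).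

Steps most likely to fail:

1. Step 10. The fold may divert into aldol cyclodehydration (C2→C7 to a resorcylate, C4→C9 or C8→C3 to carbocycles that place the aryl group on the new ring) or into pyranone formation before the Claisen closure occurs. The fallback sets out from acid chloride 12 and comes back at 17. Commercial 2',4',6'-trihydroxyacetophenone would be converted with LiHMDS (4 equiv, THF, −78 °C) into its polylithiated phenoxide-enolate and C-aroylated with 12, a modified Baker–Venkataraman construction of the diketone that needs no phenol protection. No new compound arises on this way (F0).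

2. Step 8. Proton transfer from the product to unreacted trianion, O-acylation, or aldol aromatisation of the dioxinone-bearing chain during quench and work-up may erode the aroylation. The fallback sets out from acid chloride 12 and comes back at 15 without any dioxinone. The trianion of commercial heptane-2,4,6-trione (LDA, THF) would be aroylated with 12 at its terminal carbanion to give 1-[3-(benzyloxy)-2,4,5-trimethoxyphenyl]octane-1,3,5,7-tetraone F1. Its tetraanion would be carboxylated with CO2 at the terminal methyl to give 9-[3-(benzyloxy)-2,4,5-trimethoxyphenyl]-3,5,7,9-tetraoxononanoic acid F2. Brief treatment of F2 with trimethylsilyldiazomethane in toluene/methanol at 0 °C would give ester 15.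

3. Step 9. The acylketene may be captured by the enol oxygen on C5 of its own chain instead of methanol, or the freed tetraketo ester may close thermally by an aldol pathway. The fallback sets out from 13 and comes back at 17, turning the intramolecular capture into the intended path. Heating 13 in toluene without methanol would give 6-{4-[3-(benzyloxy)-2,4,5-trimethoxyphenyl]-2,4-dioxobutyl}-4-hydroxy-2H-pyran-2-one F3. Magnesium methoxide in methanol would then open the pyrone ring to the magnesium chelate of 15 in the flask, which folds by the same C6→C1 Claisen closure to 17.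

**Further compounds**

F0 | step 10 | none | none
F1 | step 8 | 1-[3-(benzyloxy)-2,4,5-trimethoxyphenyl]octane-1,3,5,7-tetraone | CC(=O)CC(=O)CC(=O)CC(=O)c1cc(OC)c(OC)c(OCc2ccccc2)c1OC
F2 | step 8 | 9-[3-(benzyloxy)-2,4,5-trimethoxyphenyl]-3,5,7,9-tetraoxononanoic acid | OC(=O)CC(=O)CC(=O)CC(=O)CC(=O)c1cc(OC)c(OC)c(OCc2ccccc2)c1OC
F3 | step 9 | 6-{4-[3-(benzyloxy)-2,4,5-trimethoxyphenyl]-2,4-dioxobutyl}-4-hydroxy-2H-pyran-2-one | O=c1cc(O)cc(CC(=O)CC(=O)c2cc(OC)c(OC)c(OCc3ccccc3)c2OC)o1
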